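# Synthesis proposal for (5S,8R)-8-hydroxy-3-methoxy-2-methyl-5-(5-phenylpentyl)-5,6,7,8-tetrahydroquinolin-4(1H)-one (16)

## Analysis of the target

Compound 16 is a 5,6,7,8-tetrahydroquinolin-4(1H)-one. Ring A (N1, C2, C3, C4, C4a, C8a) is a fully substituted 4-pyridone, fused through the C4a=C8a bond to the saturated bridge C5–C8 of ring B. Ring A carries a methyl group at C2, a methoxy group at C3 and the carbonyl at C4. Ring B has two stereocentres, C5 (S, 5-phenylpentyl) and C8 (R, hydroxyl), which are cis and stand 1,4 to each other, so neither can be relied on to direct the other. The C8 carbinol sits next to the electron-rich heteroaromatic ring and is open to ionisation, elimination towards a dihydroquinolone and oxidation. The pyridone is polar and an ambident N/O nucleophile. The difficulty lies in placing five contiguous substituents on ring A with heteroatoms on C3 and C4 at the right oxidation level, and in setting the remote cis pair C5/C8 as one enantiomer. The strategy rests on reading ring A as a vinylogous amide: N1–C2 with its methyl is an acetamide unit, C3(OMe)–C4(=O) is a methoxyacetyl group on C4a, and the two are joined across the C4a=C8a alkene, which is the enol alkene of a 2-acylcyclohexanone.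

## Retrosynthetic reasoning

**16 from 15 (O8–Si).** The C8 hydroxyl is kept as a silyl ether through the basic steps, so the last operation is a mild desilylation of 15 with a fluoride source. Nothing else in 15 reacts with fluoride.

**15 from 12 and 13 (N1–C8a and C2–C3).** Ring A is opened at these two bonds to give bromo enone 12 and acetamide 13. These cuts are chosen because both fragments then carry every substituent of ring A at its final oxidation level: 13 supplies N1, C2 and the methyl group, and the methoxyacetyl group of 12 supplies C3, the methoxy group and C4. In the forward sense a copper-mediated C–N coupling at the vinyl bromide gives enamide 14, and base then closes C2–C3 by enolate addition to the amide carbonyl and dehydration, in the same flask.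

**12 from 11 (C8a–Br).** The vinyl bromide is traced to the ring-enol C–O bond of β-diketone 11. The forward reaction has to replace the ring oxygen and not the side-chain oxygen, and it must spare the silyl ether.

**11 from 8 and 9 (C4a–C4).** The acyl group is cut off to give ketone 8 and Weinreb amide 9. The silyloxy group on the other α-carbon of 8 blocks enolisation on that side, so lithium enolate 10 forms only towards the future C4a. Regiochemistry therefore does not depend on trapping a conjugate-addition enolate.

**8 from 4 and 6 (C5–C1′ of the chain).** The chain is removed from C5 to give enone 4 and Grignard reagent 6. A copper-catalysed asymmetric conjugate addition sets C5 under catalyst control, and magnesium enolate 7 is simply protonated. The stereocentre of 4 is 1,4 to the reacting carbon and is not touched. The organomagnesium compound is used as such, so each chain equivalent that is made is available for transfer.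

**6 from 5.** The Grignard reagent comes from bromide 5 by direct metal insertion.

**4 from 1 (C8–O).** Enone 4 is traced through alcohol 3 and racemic acetate 2 to cyclohexenone 1. The oxygen is brought in first because in 1 the α′-carbon is the only enolisable position. After the chain and acyl group are present, oxidation at that carbon would compete with the other acidic sites of 8 or 11. The single enantiomer is obtained by enzymatic resolution of 2.

## Alternatives that were turned down

**Alternative 1:** Ring B is cut at C4a–C5 and C8–C8a. In the forward sense (1E,3E)-9-phenylnona-1,3-dien-1-yl acetate A1 adds to ethyl (2E)-4-oxo-4-(2-oxo-1,3-oxazolidin-3-yl)but-2-enoate A2 in a Diels–Alder reaction under a chiral Cu(SbF6)2–tert-butyl-bis(oxazoline) Lewis acid. The product is ethyl 5-acetoxy-6-(2-oxo-1,3-oxazolidine-3-carbonyl)-2-(5-phenylpentyl)cyclohex-3-ene-1-carboxylate A3, with acetoxy, imide and alkyl groups all cis and the ester trans.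
- For it: one catalytic step builds ring B and sets both C5 and C8. The cis relation follows from the E,E geometry of the diene and the absolute sense from the catalyst, with no resolution. On stereochemical economy it is stronger than the chosen route.
- Against it: in A3 the carbons C4a and C8a are sp3 carboxyl-bearing stereocentres that must be destroyed again. The alkene has to be hydrogenated, imide and ester told apart, the C8a carboxyl turned into nitrogen, the C4a ester into a methoxymethyl ketone, ring A closed and then dehydrogenated. The acetoxy group is β to the imide carbonyl and can be lost by E1cB elimination. A β-substituted dienophile with a terminally alkylated acetoxy diene is a slow pairing for this catalyst.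
- Comparison: the chosen route sets the two centres in two separate events, but it closes ring A from fragments already at the final oxidation level and needs no redox correction afterwards.

**Alternative 2:** The C8–C8a bond is cut on an intact, O-benzylated pyridine. (4S)-4-[4-(Benzyloxy)-2-bromo-5-methoxy-6-methylpyridin-3-yl]-9-phenylnonanal A4 is activated at the bromide by NiCl2 and passed to CrCl2 bearing a chiral sulfonamide–oxazoline ligand. The pyridyl chromium species adds to the tethered aldehyde (Nozaki–Hiyama–Kishi closure) to give (5S,8R)-4-(benzyloxy)-3-methoxy-2-methyl-5-(5-phenylpentyl)-5,6,7,8-tetrahydroquinolin-8-ol A5.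
- For it: ring B and the C8 carbinol are made late in one reagent-controlled step on a finished heteroaromatic core, so no question of pyridone regiochemistry arises. On lateness of C8 and on convergence it is as strong as or stronger than the chosen route.
- Against it: A4 needs a pentasubstituted pyridine with a regiodefined bromide next to a side chain that already carries C5, which takes more steps than 12. 2-Pyridyl chromium species are less well behaved than alkenyl ones (nitrogen binds chromium, protodehalogenation competes). The ligand would have to override the conformational bias imposed by C5 in a ring closure. Chromium is needed in quantity or with a manganese and silyl chloride turnover system, and the benzyl group adds a deprotection.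
- Comparison: the chosen route makes ring A in one flask from a simple amide and a bromo enone, with catalytic copper.

**Alternative 3:** The C6–C7 bond is cut. 4-(Benzyloxy)-2-[(1S)-1-(tert-butyldimethylsilyloxy)-2-iodoethyl]-5-methoxy-6-methyl-3-(7-phenylhept-1-en-2-yl)pyridine A6 gives a primary C7 radical that adds to the terminal carbon of the 1,1-disubstituted alkene in a 6-endo closure. The tertiary C5 radical takes hydrogen from (Me3Si)3SiH to give (5S,8R)-4-(benzyloxy)-8-(tert-butyldimethylsilyloxy)-3-methoxy-2-methyl-5-(5-phenylpentyl)-5,6,7,8-tetrahydroquinoline A7.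
- For it: the conditions are neutral and tolerate every group present. The endo regiochemistry is well founded, since attack at the unsubstituted alkene carbon gives a tertiary, heteroaryl-stabilised radical. C8 can be set early by a reliable method. On functional-group tolerance it is stronger than the chosen route.
- Against it: C5 is fixed by hydrogen-atom transfer to a planar radical, guided only by the silyloxy group at C8, 1,4 across the ring. That is weak and hard to predict, and the wrong epimer cannot be repaired. A6 again requires a pentasubstituted pyridine with two ortho side chains, and a benzyl removal follows.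
- Comparison: the chosen route sets C5 in a catalyst-controlled C–C bond formation of proven type.

Key step: step 8

Assumption (chemistry): the hydrolase of step 2 is selected by screening so that it cleaves the R acetate; with an enzyme of opposite preference the recovered R acetate would be deacetylated and silylated to the same compound 4.

## Route

Step 1
Reactants: 1 cyclohex-2-en-1-one
Product: 2 rac-2-oxocyclohex-3-en-1-yl acetate (6-acetoxycyclohex-2-en-1-one)
Conditions: Mn(OAc)3·2H2O (2.5 equiv), benzene, reflux with water separation
Reagents that add atoms: manganese triacetate, CC(=O)O[Mn](OC(C)=O)OC(C)=O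
Why: α′-Acetoxylation of an enone by trivalent manganese acetate; the manganese enolate can form only at C6, the single enolisable position of 1, and acetate is transferred there, so the oxygen that becomes O8 is placed regiospecifically before any other substituent is present. The product is racemic.

Step 2
Reactants: 2 rac-2-oxocyclohex-3-en-1-yl acetate
Product: 3 (6R)-6-hydroxycyclohex-2-en-1-one
Conditions: Amano lipase PS (or pig liver esterase), phosphate buffer pH 7.0, MTBE, 25 °C, stopped near 45% conversion; chromatography
Reagents that add atoms: none
Why: Enzymatic kinetic resolution by enantioselective ester hydrolysis; the enzyme fixes the configuration of the future C8, and the unreacted S enantiomer of 2 is separated as the acetate. The near-neutral buffer avoids enolisation of the α-ketol.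

Step 3
Reactants: 3 (6R)-6-hydroxycyclohex-2-en-1-one
Product: 4 (6R)-6-(tert-butyldimethylsilyloxy)cyclohex-2-en-1-one
Conditions: TBSCl, imidazole, DMF, 0 °C to rt
Reagents that add atoms: tert-butyldimethylsilyl chloride, CC(C)(C)[Si](C)(C)Cl
Why: Standard silylation of a secondary alcohol under weakly basic conditions that should not epimerise the α-oxygenated ketone; the silyl ether later blocks enolisation towards this carbon.

Step 4
Reactants: 5 (5-bromopentyl)benzene
Product: 6 (5-phenylpentyl)magnesium bromide
Conditions: Mg turnings, I2 (cat.), Et2O, reflux; solution titrated and used directly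
Reagents that add atoms: magnesium, [Mg]
Why: Grignard reagent formation by insertion of magnesium into the primary C–Br bond; slow addition of 5 to excess metal in dilute ether should keep Wurtz homocoupling low, and the ethereal solution is the form required for the copper-catalysed addition of step 5.

Step 5
Reactants: 4 (6R)-6-(tert-butyldimethylsilyloxy)cyclohex-2-en-1-one; 6 (5-phenylpentyl)magnesium bromide
Product: 8 (2R,5S)-2-(tert-butyldimethylsilyloxy)-5-(5-phenylpentyl)cyclohexan-1-one, via magnesium enolate 7 (not isolated)
Conditions: CuBr·SMe2 (5 mol%), 1-[α-(dimethylamino)-2-(diphenylphosphino)benzyl]-2-(diphenylphosphino)ferrocene (6 mol%; TaniaPhos-type ligand, the enantiomer that leads to (S)-3-alkylcyclohexanones from the parent enone), Et2O, −40 °C, slow addition of 6 (1.2 equiv); aq. NH4Cl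
Reagents that add atoms: none
Why: Copper-catalysed asymmetric conjugate addition of a Grignard reagent to a cyclic enone with a chiral ferrocenyl diphosphine; the diphosphine-bound alkylcopper species formed by transmetallation adds 1,4 much faster than free 6 adds 1,2 when 6 is introduced slowly at low temperature. The ligand should deliver the chain to the face of the β-carbon that gives the S centre, as with the unsubstituted enone; the silyloxy group is 1,4 to the reacting carbon, so the catalyst and not the substrate is expected to decide the face, and with the R enone this gives the cis (2R,5S) ketone. Enolate 7 forms away from the silyloxy carbon, so that centre is untouched on protonation.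

Step 6
Reactants: 8 (2R,5S)-2-(tert-butyldimethylsilyloxy)-5-(5-phenylpentyl)cyclohexan-1-one; 9 N,2-dimethoxy-N-methylacetamide
Product: 11 1-[(3R,6S)-3-(tert-butyldimethylsilyloxy)-2-hydroxy-6-(5-phenylpentyl)cyclohex-1-en-1-yl]-2-methoxyethan-1-one (ring-enol form of the β-diketone), via lithium enolate 10 (not isolated)
Conditions: LiN(iPr)2 (1.1 equiv), THF, −78 °C; then 9, −78 to 0 °C; aq. NH4Cl
Reagents that add atoms: none
Why: Kinetic deprotonation of an α-silyloxy ketone occurs at the unsubstituted α-methylene, and the lithium enolate is C-acylated by the Weinreb amide; the chelated tetrahedral adduct lasts until work-up, so the acidic diketone never quenches unreacted enolate. The product enolises between the two carbonyls, which removes the stereocentre at the future C4a and shields the C–H of the future C8 from base.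

Step 7
Reactants: 11 1-[(3R,6S)-3-(tert-butyldimethylsilyloxy)-2-hydroxy-6-(5-phenylpentyl)cyclohex-1-en-1-yl]-2-methoxyethan-1-one
Product: 12 1-[(3R,6S)-2-bromo-3-(tert-butyldimethylsilyloxy)-6-(5-phenylpentyl)cyclohex-1-en-1-yl]-2-methoxyethan-1-one
Conditions: Ph3PBr2 (1.1 equiv), Et3N, CH2Cl2, −20 to 0 °C
Reagents that add atoms: triphenylphosphine dibromide, BrP(Br)(c1ccccc1)(c1ccccc1)c1ccccc1
Why: Conversion of a β-diketone enol into a β-bromo enone by O-phosphonium formation, conjugate addition of bromide and loss of Ph3PO. The ring oxygen is expected to be the one replaced, because this keeps the tetrasubstituted alkene endocyclic and conjugated to the side-chain ketone, whereas the exocyclic isomer would suffer allylic strain against the C6 chain. Amine buffering and low temperature protect the silyl ether.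

Step 8
Reactants: 12 1-[(3R,6S)-2-bromo-3-(tert-butyldimethylsilyloxy)-6-(5-phenylpentyl)cyclohex-1-en-1-yl]-2-methoxyethan-1-one; 13 acetamide
Product: 15 (5S,8R)-8-(tert-butyldimethylsilyloxy)-3-methoxy-2-methyl-5-(5-phenylpentyl)-5,6,7,8-tetrahydroquinolin-4(1H)-one, via enamide 14 (not isolated)
Conditions: CuI (10 mol%), MeNHCH2CH2NHMe (20 mol%), K2CO3 (2 equiv), 1,4-dioxane, 90 °C; then NaOtBu (2 equiv), 100 °C, same flask; aq. NH4Cl
Reagents that add atoms: none
Why: This is a Goldberg-type vinyl amidation followed by a Camps cyclisation, the sequence known for 2-halophenyl ketones leading to 4-quinolones, applied here to a cyclic β-bromo enone. The diamine-ligated monovalent copper amidate of 13 substitutes the bromide of 12, a vinylogous acyl bromide activated by the conjugated ketone, forming N1–C8a and giving enamide 14. tert-Butoxide then forms the enolate of the α-methoxy ketone, which attacks the acetamide carbonyl six atoms away in a 6-(enolendo)-exo-trig aldol-type closure (C2–C3), and dehydration aromatises ring A to the 4-pyridone. No stereocentre is formed; C5 and C8 should pass through unchanged, since C5–H is only allylic and C8–H is γ to the ketone and flanked by the bulky silyl ether. The step needs N- and not O-bonding of the amide, which the copper amidate secures. It also needs closure through the ketone enolate and not through the acetamide methyl, which would lead to a 2-pyridone; the methoxy group makes the ketone α-methylene the more acidic carbon acid, and after N–H deprotonation the acetyl methyl belongs to an electron-rich imidate that hardly enolises. C2, C3 and C4 arrive at their final oxidation level, so no redox step follows.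

Step 9
Reactants: 15 (5S,8R)-8-(tert-butyldimethylsilyloxy)-3-methoxy-2-methyl-5-(5-phenylpentyl)-5,6,7,8-tetrahydroquinolin-4(1H)-one
Product: 16 (5S,8R)-8-hydroxy-3-methoxy-2-methyl-5-(5-phenylpentyl)-5,6,7,8-tetrahydroquinolin-4(1H)-one
Conditions: Bu4NF, AcOH (1:1), THF, 0 °C to rt
Reagents that add atoms: none
Why: Fluoride-mediated cleavage of the Si–O bond; buffering with acetic acid keeps the medium near neutral, so the C8 carbinol should be neither ionised nor eliminated and its configuration is retained.

## Compound list

1 | cyclohex-2-en-1-one | O=C1C=CCCC1 | starting material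
2 | rac-2-oxocyclohex-3-en-1-yl acetate | CC(=O)OC1CCC=CC1=O | intermediate
3 | (6R)-6-hydroxycyclohex-2-en-1-one | O=C1C=CCC[C@H]1O | intermediate
4 | (6R)-6-(tert-butyldimethylsilyloxy)cyclohex-2-en-1-one | O=C1C=CCC[C@H]1O[Si](C)(C)C(C)(C)C | intermediate
5 | (5-bromopentyl)benzene | BrCCCCCc1ccccc1 | starting material
6 | (5-phenylpentyl)magnesium bromide | Br[Mg]CCCCCc1ccccc1 | intermediate
7 | bromo[(3S,6R)-6-(tert-butyldimethylsilyloxy)-3-(5-phenylpentyl)cyclohex-1-en-1-olato]magnesium | Br[Mg]OC1=C[C@@H](CCCCCc2ccccc2)CC[C@H]1O[Si](C)(C)C(C)(C)C | intermediate
8 | (2R,5S)-2-(tert-butyldimethylsilyloxy)-5-(5-phenylpentyl)cyclohexan-1-one | O=C1C[C@@H](CCCCCc2ccccc2)CC[C@H]1O[Si](C)(C)C(C)(C)C | intermediate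
9 | N,2-dimethoxy-N-methylacetamide | COCC(=O)N(C)OC | starting material
10 | lithium (3S,6R)-6-(tert-butyldimethylsilyloxy)-3-(5-phenylpentyl)cyclohex-1-en-1-olate | [Li]OC1=C[C@@H](CCCCCc2ccccc2)CC[C@H]1O[Si](C)(C)C(C)(C)C | intermediate
11 | 1-[(3R,6S)-3-(tert-butyldimethylsilyloxy)-2-hydroxy-6-(5-phenylpentyl)cyclohex-1-en-1-yl]-2-methoxyethan-1-one | OC2=C(C(=O)COC)[C@@H](CCCCCc1ccccc1)CC[C@H]2O[Si](C)(C)C(C)(C)C | intermediate
12 | 1-[(3R,6S)-2-bromo-3-(tert-butyldimethylsilyloxy)-6-(5-phenylpentyl)cyclohex-1-en-1-yl]-2-methoxyethan-1-one | BrC2=C(C(=O)COC)[C@@H](CCCCCc1ccccc1)CC[C@H]2O[Si](C)(C)C(C)(C)C | intermediate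
13 | acetamide | CC(N)=O | starting material
14 | N-[(3S,6R)-6-(tert-butyldimethylsilyloxy)-2-(methoxyacetyl)-3-(5-phenylpentyl)cyclohex-1-en-1-yl]acetamide | CC(=O)NC2=C(C(=O)COC)[C@@H](CCCCCc1ccccc1)CC[C@H]2O[Si](C)(C)C(C)(C)C | intermediate
15 | (5S,8R)-8-(tert-butyldimethylsilyloxy)-3-methoxy-2-methyl-5-(5-phenylpentyl)-5,6,7,8-tetrahydroquinolin-4(1H)-one | COc1c(C)[nH]c2c(c1=O)[C@@H](CCCCCc1ccccc1)CC[C@H]2O[Si](C)(C)C(C)(C)C | intermediate
16 | (5S,8R)-8-hydroxy-3-methoxy-2-methyl-5-(5-phenylpentyl)-5,6,7,8-tetrahydroquinolin-4(1H)-one | COc1c(C)[nH]c2c(c1=O)[C@@H](CCCCCc1ccccc1)CC[C@H]2O | target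

## Step count and least certain steps

Total: 9 steps. Longest linear sequence: 8 steps (steps 1, 2, 3, 5, 6, 7, 8, 9 from compound 1); step 4 is a one-step side branch.

**Step 8 (key step).** The C–N coupling may stall, because the bromide is tetrasubstituted, flanked by the silyloxy-bearing carbon, and the neighbouring keto ether can sequester copper. The closure may also run in part through the acetamide methyl onto the ketone (2-pyridone formation), and hot alkoxide may cause some loss of the silyl group. Early desilylation would only anticipate step 9. Fallback, setting out from 12: ammonia in methanol displaces the bromide by addition–elimination without metal to give 1-[(3R,6S)-2-amino-3-(tert-butyldimethylsilyloxy)-6-(5-phenylpentyl)cyclohex-1-en-1-yl]-2-methoxyethan-1-one F1. Heating F1 with N,N-dimethylacetamide dimethyl acetal in toluene gives N′-[(3S,6R)-6-(tert-butyldimethylsilyloxy)-2-(methoxyacetyl)-3-(5-phenylpentyl)cyclohex-1-en-1-yl]-N,N-dimethylethanimidamide F2. In F2 the only carbon nucleophile is the methoxy-substituted methylene and the only electrophile is the amidine carbon, so base-induced cyclocondensation (NaOtBu, THF) with loss of the amine can give only the 4-pyridone. The sequence comes back to the route at 15.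

**Step 7.** The phosphonium reagent may activate the side-chain oxygen instead of the hindered ring oxygen, giving the exocyclic bromoalkylidene ketone, and it may attack the silyl ether (bromodesilylation). Fallback, setting out from 11: O-sulfonylation with Tf2O and iPr2NEt in CH2Cl2 at −78 °C, conditions that leave silyl ethers alone, gives (3S,6R)-6-(tert-butyldimethylsilyloxy)-2-(methoxyacetyl)-3-(5-phenylpentyl)cyclohex-1-en-1-yl trifluoromethanesulfonate F3. F3 is coupled with 13 using Pd2(dba)3, Xantphos and Cs2CO3 in dioxane, a known amidation of enol triflates. This comes back to the route at enamide 14, which is closed with NaOtBu as in step 8.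

**Step 5.** Facial selectivity may be poor if the catalyst and the silyloxy-bearing centre form a mismatched pair, and uncatalysed 1,2-addition of the Grignard reagent to the α-oxygenated, more electrophilic ketone may compete with the copper-mediated 1,4-pathway. Fallback, setting out from 4: hydroboration of 5-phenylpent-1-yne with pinacolborane gives (E)-4,4,5,5-tetramethyl-2-(5-phenylpent-1-en-1-yl)-1,3,2-dioxaborolane F4. A rhodium-catalysed Hayashi–Miyaura addition of F4 to 4 ([Rh(OH)(cod)]2, (S)-BINAP, dioxane–water) gives (2R,5S)-2-(tert-butyldimethylsilyloxy)-5-[(1E)-5-phenylpent-1-en-1-yl]cyclohexan-1-one F5. This catalyst discriminates enone faces by a different mechanism that is little affected by remote substituents, and the neutral boron reagent cannot add 1,2. Hydrogenation of F5 (H2, Pd/C, EtOAc) comes back to the route at 8.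

**Step 6.** Acylation of the hindered enolate may be incomplete. On warming, proton transfer could equilibrate the enolate and epimerise the silyloxy-bearing carbon. Fallback, setting out from 8: enolate 10 is formed as before and added to methoxyacetaldehyde at −78 °C to give (2R,5S)-2-(tert-butyldimethylsilyloxy)-6-(1-hydroxy-2-methoxyethyl)-5-(5-phenylpentyl)cyclohexan-1-one F6 as a mixture at the two new centres. Oxidation with Dess–Martin periodinane removes both and comes back to the route at 11.

**Step 2.** The hydrolase may discriminate the enantiomers insufficiently, and the α-ketol may partly racemise during hydrolysis or isolation. A resolution also discards half of the material. Fallback, setting out from 2: non-selective methanolysis (K2CO3, MeOH, 0 °C) gives rac-6-hydroxycyclohex-2-en-1-one F7, and silylation as in step 3 gives rac-6-(tert-butyldimethylsilyloxy)cyclohex-2-en-1-one F8. The catalyst-controlled conjugate addition of step 5 is then run on F8 with 6. The catalyst should fix the chain-bearing centre in both enantiomers of F8, giving 8 together with its epimer (2S,5S)-2-(tert-butyldimethylsilyloxy)-5-(5-phenylpentyl)cyclohexan-1-one F9. The two are separated by chromatography, and F9 can be re-equilibrated at the silyloxy-bearing carbon with DBU and recycled. The sequence comes back to the route at 8.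

## Further compounds

F1 | step 8 | 1-[(3R,6S)-2-amino-3-(tert-butyldimethylsilyloxy)-6-(5-phenylpentyl)cyclohex-1-en-1-yl]-2-methoxyethan-1-one | NC2=C(C(=O)COC)[C@@H](CCCCCc1ccccc1)CC[C@H]2O[Si](C)(C)C(C)(C)C
F2 | step 8 | N′-[(3S,6R)-6-(tert-butyldimethylsilyloxy)-2-(methoxyacetyl)-3-(5-phenylpentyl)cyclohex-1-en-1-yl]-N,N-dimethylethanimidamide | CN(C)C(C)=NC2=C(C(=O)COC)[C@@H](CCCCCc1ccccc1)CC[C@H]2O[Si](C)(C)C(C)(C)C
F3 | step 7 | (3S,6R)-6-(tert-butyldimethylsilyloxy)-2-(methoxyacetyl)-3-(5-phenylpentyl)cyclohex-1-en-1-yl trifluoromethanesulfonate | O=S(=O)(OC2=C(C(=O)COC)[C@@H](CCCCCc1ccccc1)CC[C@H]2O[Si](C)(C)C(C)(C)C)C(F)(F)F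
F4 | step 5 | (E)-4,4,5,5-tetramethyl-2-(5-phenylpent-1-en-1-yl)-1,3,2-dioxaborolane | CC1(C)OB(/C=C/CCCc2ccccc2)OC1(C)C
F5 | step 5 | (2R,5S)-2-(tert-butyldimethylsilyloxy)-5-[(1E)-5-phenylpent-1-en-1-yl]cyclohexan-1-one | O=C1C[C@@H](/C=C/CCCc2ccccc2)CC[C@H]1O[Si](C)(C)C(C)(C)C
F6 | step 6 | (2R,5S)-2-(tert-butyldimethylsilyloxy)-6-(1-hydroxy-2-methoxyethyl)-5-(5-phenylpentyl)cyclohexan-1-one (mixture at C6 and the carbinol) | O=C1C(C(O)COC)[C@@H](CCCCCc2ccccc2)CC[C@H]1O[Si](C)(C)C(C)(C)C
F7 | step 2 | rac-6-hydroxycyclohex-2-en-1-one | O=C1C=CCCC1O
F8 | step 2 | rac-6-(tert-butyldimethylsilyloxy)cyclohex-2-en-1-one | O=C1C=CCCC1O[Si](C)(C)C(C)(C)C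
F9 | step 2 | (2S,5S)-2-(tert-butyldimethylsilyloxy)-5-(5-phenylpentyl)cyclohexan-1-one | O=C1C[C@@H](CCCCCc2ccccc2)CC[C@@H]1O[Si](C)(C)C(C)(C)C
A1 | alternative 1 | (1E,3E)-9-phenylnona-1,3-dien-1-yl acetate | CC(=O)O/C=C/C=C/CCCCCc1ccccc1
A2 | alternative 1 | ethyl (2E)-4-oxo-4-(2-oxo-1,3-oxazolidin-3-yl)but-2-enoate | CCOC(=O)/C=C/C(=O)N1CCOC1=O
A3 | alternative 1 | ethyl 5-acetoxy-6-(2-oxo-1,3-oxazolidine-3-carbonyl)-2-(5-phenylpentyl)cyclohex-3-ene-1-carboxylate, acetoxy, imide and alkyl groups all cis, ester trans, enantiomer as in the SMILES | O=C(N3CCOC3=O)[C@H]2[C@H](C(=O)OCC)[C@@H](CCCCCc1ccccc1)C=C[C@H]2OC(C)=O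
A4 | alternative 2 | (4S)-4-[4-(benzyloxy)-2-bromo-5-methoxy-6-methylpyridin-3-yl]-9-phenylnonanal | Cc1nc(Br)c(c(OCc3ccccc3)c1OC)[C@@H](CCCCCc1ccccc1)CCC=O
A5 | alternative 2 | (5S,8R)-4-(benzyloxy)-3-methoxy-2-methyl-5-(5-phenylpentyl)-5,6,7,8-tetrahydroquinolin-8-ol | Cc1nc2c(c(OCc3ccccc3)c1OC)[C@@H](CCCCCc1ccccc1)CC[C@H]2O
A6 | alternative 3 | 4-(benzyloxy)-2-[(1S)-1-(tert-butyldimethylsilyloxy)-2-iodoethyl]-5-methoxy-6-methyl-3-(7-phenylhept-1-en-2-yl)pyridine | Cc1nc([C@@H](CI)O[Si](C)(C)C(C)(C)C)c(C(=C)CCCCCc2ccccc2)c(OCc2ccccc2)c1OC
A7 | alternative 3 | (5S,8R)-4-(benzyloxy)-8-(tert-butyldimethylsilyloxy)-3-methoxy-2-methyl-5-(5-phenylpentyl)-5,6,7,8-tetrahydroquinoline | Cc1nc2c(c(OCc3ccccc3)c1OC)[C@@H](CCCCCc1ccccc1)CC[C@H]2O[Si](C)(C)C(C)(C)C
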